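## Analysis of the target

Target 38 is a trans-clerodane diol mono-ester, and clerodane numbering is used throughout: ring A is C1–C5 plus C10 and carries the C3=C4 alkene with methyl C18 on C4; ring B is C5–C10; methyls C19, C17 and C20 sit on C5, C8 and C9; the chain C11–C16 leaves C9. The four stereocentres are contiguous (C5, C10, C9, C8; 5R,8R,9S,10R). In the usual drawing (ring A left, C10 at the top of the fusion bond) H-10 is β and trans to the angular methyl C19 (α), C19 and C20 are syn-diaxial on ring B, C17 is equatorial and cis to C20, and C11 is β. The chain ends in an (E)-trisubstituted alkene C13=C14 with two differentiated allylic oxygens, a free hydroxyl on C16 and the icosanoate on C15. Because these two CH2O groups are trans across the alkene the acyl group cannot migrate, but both are ionisable allylic positions, and the ester rules out strongly basic or reducing conditions at the end. The trisubstituted ring alkene can migrate under acid. The difficulty is that two quaternary carbons (C5 and C9) flank the methine C10 in a decalin without any heteroatom handle, so every stereocentre has to be fixed in a C–C bond-forming event. The strategy rests on ring A: it is a cyclohexene whose fusion bond C5–C10 joins the methyl-bearing C5 to the methine C10. With the alkene moved formally to C1=C2 and C18 raised to an ester, ring A is the adduct of a C10=C1–C2=C3 diene and a C4=C5 β-methyl enoate, linked by the C6–C9 chain that already holds C8 and C9.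

## Retrosynthetic reasoning

**C16–O and C12–C13.** Target 38 is the desilylation product of 37. Compound 37 is cut at the sp3–sp2 bond C12–C13 into alkyl iodide 29 (used as zinc reagent 36) and alkenyl iodide 35. This separates the decalin with all four stereocentres from an achiral chain that already carries the fatty ester and the alkene geometry. A cut at C13=C14 would bring an E/Z problem and a late differentiation of two allylic hydroxyls; a cut at C9–C11 would require coupling at a quaternary carbon. The forward coupling has to retain the alkene geometry and tolerate an allylic ester.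

**Side-chain fragment.** Ester 35 comes from alcohol 33 and acid 34. Iodoalkene 33 is traced to alkyne 31 and diol 30. A hydroxyl-directed trans-hydroalumination fixes the geometry and also places the free hydroxyl (future O15) and the silyl ether (future O16) on the correct carbons, so the two oxygens never have to be told apart later.

**Functional-group adjustment of the decalin.** Iodide 29 goes back through alcohol 28 and silyl ether 27. The C18 methyl of 27 is derived from the allylic alcohol 25 and the enoate 24. The C3=C4 alkene of 24 comes from the saturated ester 21 by dehydrogenation; C5 is quaternary, so elimination can only run towards C3. Compound 21 comes from 20 by saturation of C1=C2, and the C12 oxygen of 20 and 19 comes from the vinyl group of 17. These steps move the alkene from the position the cycloaddition creates to the position the target needs and use the ester that activated the dienophile as the source of C18.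

**Key disconnection (C5–C10 and C3–C4).** Adduct 17 is opened by a retro-[4+2] to triene 16. Both rings, the quaternary C5, C10 and the C18 carbon are gained in one step. The methyl sits on the dienophile carbon C5 rather than on a diene terminus, so the quaternary centre forms at the more reactive partner. The forward reaction has to give the trans ring fusion and the correct diene face relative to C8 and C9.

**Chain ends of the triene.** Triene 16 is cut at C4=C5 (olefination of methyl ketone 15), then at C5–C19 (15 from ester 13), then at C10=C1 (diene olefination of aldehyde 11). This order is chosen because aldehyde and ester in 11 are chemically distinct, so each end can be extended without protecting the other.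

**Ring cleavage.** Aldehyde ester 11 arises from ketol 10 and enol ether 8 by cleaving the C5–C10 bond of a cyclohexanone, the same bond that step 11 forms again. The six-membered ring is a temporary template in which C9 is set relative to C8; it is opened so that C5 and C10 can be extended into dienophile and diene.

**C9–C11 and C9–C20.** Enol ether 8 comes from enone 7 by conjugate addition of the vinyl group anti to the C17 methyl. Enone 7 comes from 5 through 6 by β-methylation with return to the enone. Methyl first and vinyl second is the order that gives C17 and C20 cis.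

**C6–C7 and ring formation.** Enone 5 comes from keto aldehyde 3 by aldol condensation, and 3 from propanal 1 and enone 2 by a catalytic asymmetric Michael addition. This sets C8, from which all other stereocentres are derived.

## Alternatives that were turned down

**Alternative 1:** Ring A alone is cut at C4–C5 and C1–C10 into silyloxydiene A1 and the (E)-α-methyl enal A2. In the forward sense a chiral oxazaborolidinium-type Lewis acid would catalyse their Diels–Alder union to cyclohexene carbaldehyde A3, setting C5 (quaternary, methyl and formyl) and C10.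
- For it: the absolute configuration comes from a catalyst and achiral feedstocks; the E geometry of A2 becomes the cis relation of C19 and C9; such catalysed additions to 1-oxygenated dienes are regio- and endo-selective. On enantiocontrol this plan is stronger than the chosen one, whose diene-face selectivity in step 11 rests on a conformational bias.
- Against it: A3 holds only ring A and two of the four stereocentres. Ring B would have to be annulated from the neopentyl aldehyde (C6) and the benzyloxymethyl arm (C9), with quaternary C9 and C8 set late by substrate control beside an existing quaternary centre. The C1 silyloxy group is an oxygen the target lacks; C4 is a bare methylene, so C18 and the C3=C4 alkene still need an allylic functionalisation.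
- Comparison: the sequence from A3 to the decalin would be clearly longer than that from 16 to 29. The chosen route forms both rings and three stereocentres and carries C18 in one step.

**Alternative 2:** No ring bond is cut. The clerodane is traced to ent-labdane A4 (exocyclic C8=C17 alkene, gem-dimethyl at C4, methyl on C10). Forward, a strong Brønsted acid in a fluorinated alcohol protonates C17; the C8 cation is relayed by four antiperiplanar 1,2-shifts (H-9 to C8, the C10 methyl to C9, H-5 to C10, the axial C4 methyl to C5) and loss of H-3 gives pivalate A5, the pivalate of alcohol 28.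
- For it: the whole decalin with all four stereocentres in one operation, each shift suprafacial and stereospecific, and the endgame from 28 unchanged. On step count this plan is clearly stronger.
- Against it: A4 must belong to the ent series, whereas the cheap labdane feedstocks belong to the normal series and would lead to the enantiomer of 38. The cascade can stop at every cationic station (proton loss after one or two shifts, alkenes around C10, exocyclic versus endocyclic alkene at C4). The full relay builds up the C19/C20 syn-diaxial strain, so it is not strongly downhill, and the isomeric olefins are hard to separate.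
- Comparison: the chosen strategy gives up brevity for stepwise, individually controllable bond formations from commodity chemicals and a single skeleton after the key step.

**Alternative 3:** Ring A is cut at C4–C5 together with the auxiliary bond C4–C19, giving diazoketone A6: a fully substituted ring B with the exocyclic C5=C19 methylene and the diazoketone arm on C10. Forward, a dirhodium tetracarboxylate (divalent rhodium) generates a carbenoid at C4 that adds across C5=C19 to cyclopropyl ketone A7. Reductive opening of C4–C19 would later unveil the C19 methyl, and the C3 ketone would serve to introduce C18 and the alkene.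
- For it: the carbenoid is delivered from the equatorial C10 arm, so the configuration of quaternary C5 is fixed by geometry. On the security of C5 this plan is stronger than a cycloaddition transition state that has to be biased. The chemistry is catalytic and mild.
- Against it: A6 presupposes C8, C9 and C10 on a preformed ring, so the hardest stereochemical problem (quaternary C9 beside C10) must be solved before the key step, which then makes only one ring and one stereocentre. Diazoketone preparation, competing C–H insertion, and at least five further operations after A7 add length.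
- Comparison: the chosen strategy constructs more per step (C5, C10, both rings and the C18 carbon at once) from a chain whose two stereocentres come from one cyclohexenone.

Key step: step 11

Assumption: the (S)-configured prolinol ether is taken to give the (R)-aldehyde 3 by the usual shielding model of the (E)-enamine; if the sense were opposite, the (R)-catalyst would be used and nothing else would change.

## Route

Step 1
Reactants: 1 propanal; 2 but-3-en-2-one (methyl vinyl ketone)
Product: 3 (2R)-2-methyl-5-oxohexanal
Conditions: (S)-2-[methoxy(diphenyl)methyl]pyrrolidine (5 mol %), ethyl 3,4-dihydroxybenzoate (20 mol %), neat, 4 °C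
Reagents that add atoms: none
Why: Enamine-mediated asymmetric Michael addition; the diarylmethyl group shields one face of the (E)-enamine of 1, so the enone adds to the open face and sets C8, the centre from which all others are derived.

Step 2
Reactants: 3 (2R)-2-methyl-5-oxohexanal
Product: 5 (4R)-4-methylcyclohex-2-en-1-one, via aldol adduct 4 (not isolated)
Conditions: aq. KOH (0.1 M), Bu4NOH (cat.), Et2O–THF, reflux
Reagents that add atoms: none
Why: Intramolecular aldol condensation (methyl-ketone enolate onto the aldehyde, 6-enolexo) with E1cB dehydration; the stereocentre becomes the γ-carbon of the enone, and ring closure should outpace enolisation of the aldehyde, which is to be verified by the enantiomeric purity of 5.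

Step 3
Reactants: 5 (4R)-4-methylcyclohex-2-en-1-one
Product: 6 {[(3S,4R)-3,4-dimethylcyclohex-1-en-1-yl]oxy}trimethylsilane
Conditions: MeMgBr, CuBr·SMe2 (10 mol %), Me3SiCl, DMPU, THF, −78 °C
Reagents that add atoms: methylmagnesium bromide, C[Mg]Br; chlorotrimethylsilane, C[Si](C)(C)Cl
Why: Copper-catalysed conjugate addition with in-situ silylation of the enolate; the methyl enters trans to the C4 methyl, but this centre is planarised again in step 4, and the regiodefined enol ether is what matters.

Step 4
Reactants: 6 {[(3S,4R)-3,4-dimethylcyclohex-1-en-1-yl]oxy}trimethylsilane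
Product: 7 (4R)-3,4-dimethylcyclohex-2-en-1-one
Conditions: Pd(OAc)2 (10 mol %), O2 (1 atm), DMSO, rt
Reagents that add atoms: none
Why: Saegusa–Ito dehydrogenation; the oxa-π-allyl divalent palladium species from 6 undergoes β-hydride elimination at C3 and restores the enone with the new β-methyl (C20), and the neutral conditions leave C4 untouched.

Step 5
Reactants: 7 (4R)-3,4-dimethylcyclohex-2-en-1-one
Product: 8 {[(3S,4R)-3-ethenyl-3,4-dimethylcyclohex-1-en-1-yl]oxy}trimethylsilane
Conditions: CH2=CHMgBr, CuBr·SMe2 (20 mol %), Me3SiCl, HMPA, THF, −78 °C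
Reagents that add atoms: vinylmagnesium bromide, C=C[Mg]Br; chlorotrimethylsilane, C[Si](C)(C)Cl
Why: Copper-catalysed 1,4-addition to the β,β-disubstituted enone accelerated by the silyl chloride; the vinyl group attacks C3 axially, anti to the pseudoaxial C4 methyl (which avoids A(1,2) strain with the C3 methyl), so quaternary C9 is set with C17 and C20 cis, and the enolate is trapped regiospecifically between the future C5 and C10.

Step 6
Reactants: 8 {[(3S,4R)-3-ethenyl-3,4-dimethylcyclohex-1-en-1-yl]oxy}trimethylsilane
Product: 10 (3S,4R)-3-ethenyl-2-hydroxy-3,4-dimethylcyclohexan-1-one (C2 epimers), via silyloxy ketone 9 (not isolated)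
Conditions: mCPBA, NaHCO3, CH2Cl2, 0 °C; then 1 M HCl, THF, rt
Reagents that add atoms: 3-chloroperoxybenzoic acid, OOC(=O)c1cccc(Cl)c1
Why: Rubottom oxidation; the electron-rich enol ether is epoxidised far faster than the monosubstituted vinyl group and the silyloxy epoxide rearranges to the α-silyloxy ketone, hydrolysed on work-up; the C2 configuration is irrelevant because this carbon becomes the aldehyde.

Step 7
Reactants: 10 (3S,4R)-3-ethenyl-2-hydroxy-3,4-dimethylcyclohexan-1-one
Product: 11 methyl (4R,5S)-5-formyl-4,5-dimethylhept-6-enoate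
Conditions: Pb(OAc)4, MeOH–benzene (1:1), 0 °C
Reagents that add atoms: methanol, CO
Why: Glycol-type cleavage of the α-ketol by tetravalent lead in methanol; the hemiketal carbon leaves as the methyl ester (C5) and the carbinol carbon as the aldehyde (C10), which is α-quaternary and can neither epimerise nor conjugate.

Step 8
Reactants: 11 methyl (4R,5S)-5-formyl-4,5-dimethylhept-6-enoate
Product: 13 methyl (4R,5S,6E)-5-ethenyl-4,5-dimethylnona-6,8-dienoate, via hydroxyphosphonate adduct 12 (not isolated)
Conditions: CH2=CHCH2P(O)(OEt)2, n-BuLi, THF, −78 °C; 11; then HMPA, −78 °C → rt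
Reagents that add atoms: diethyl allylphosphonate, C=CCP(=O)(OCC)OCC
Why: Horner–Wadsworth–Emmons-type diene synthesis; α-addition of the lithiated allylphosphonate to the aldehyde and HMPA-promoted loss of phosphate from adduct 12 should give the terminal (E)-diene, and at −78 °C the aldehyde reacts well before the methyl ester.

Step 9
Reactants: 13 methyl (4R,5S,6E)-5-ethenyl-4,5-dimethylnona-6,8-dienoate
Product: 15 (5R,6S,7E)-6-ethenyl-5,6-dimethyldeca-7,9-dien-2-one, via Weinreb amide 14 (not isolated)
Conditions: MeNH(OMe)·HCl, iPrMgCl, THF, −20 °C; then MeMgBr, 0 °C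
Reagents that add atoms: methylmagnesium bromide, C[Mg]Br
Why: Aminolysis of the ester by the magnesium amide gives Weinreb amide 14, whose chelated tetrahedral adduct with the Grignard reagent stops at the ketone stage; the methyl introduced is C19.

Step 10
Reactants: 15 (5R,6S,7E)-6-ethenyl-5,6-dimethyldeca-7,9-dien-2-one
Product: 16 methyl (2E,6R,7S,8E)-7-ethenyl-3,6,7-trimethylundeca-2,8,10-trienoate
Conditions: (MeO)2P(O)CH2CO2Me, NaH, THF, 0 → 50 °C; chromatographic removal of the (2Z) isomer
Reagents that add atoms: trimethyl phosphonoacetate, COC(=O)CP(=O)(OC)OC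
Why: Horner–Wadsworth–Emmons olefination of the methyl ketone; the (2E) enoate (ester trans to the chain) should predominate, and the (2Z) isomer has to be removed because it would lead to cis-fused adducts in step 11.

Step 11
Reactants: 16 methyl (2E,6R,7S,8E)-7-ethenyl-3,6,7-trimethylundeca-2,8,10-trienoate
Product: 17 methyl (4R,5R,8R,9S,10S)-13,14,15,16-tetranorcleroda-1,11-dien-18-oate
Conditions: EtAlCl2 (1.2 equiv), CH2Cl2, −78 °C → rt
Reagents that add atoms: none
Why: EtAlCl2 binds the ester carbonyl of the (E)-enoate and lowers its LUMO, and the terminal diene adds across C4=C5 in a concerted, asynchronous [4+2] step in which the bond from the enoate β-carbon C5 to C10 is the more advanced. The closest known reaction type is the Lewis-acid-promoted intramolecular Diels–Alder reaction of 2,8,10-undecatrienoates (1,7,9-decatriene type), which gives trans-fused octalins. Ring A is closed by the cycloaddition itself (all six atoms from diene and dienophile), ring B by the four-carbon tether as C5–C10 forms, formally a 6-exo-trig closure onto the enoate β-carbon. For C5 and C10, the aluminium-bound ester prefers the endo position; ester and C19 are cis on the (E)-dienophile, so the tether is exo and, with the (E)-diene, H-10 and C19 end up trans. For C4, suprafacial addition keeps the ester cis to C19 (4α), a centre that is erased in step 15. Relative to the preset C8 and C9, the diene face is chosen by a chair-like tether with C17 equatorial, which places C20 axial and the vinyl group equatorial. The step needs endo/exo and diene-face selectivity (regiochemistry is fixed by the tether); the first is secured by the Lewis acid and the two alkene geometries, the second by the equatorial preference of C17, which is the weaker of the two controls.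

Step 12
Reactants: 17 methyl (4R,5R,8R,9S,10S)-13,14,15,16-tetranorcleroda-1,11-dien-18-oate
Product: 19 methyl (4R,5R,8R,9S,10R)-12-hydroxy-13,14,15,16-tetranorclerod-1-en-18-oate, via alkylborane 18 (not isolated)
Conditions: 9-BBN-H, THF, 0 °C → rt; then 30 % H2O2, aq. NaOH, 0 °C
Reagents that add atoms: hydrogen peroxide, OO
Why: Hydroboration–oxidation; the bulky borane adds to the terminal CH2 of the vinyl group and leaves the 1,2-disubstituted ring alkene and the hindered ester alone, so oxidation of 18 gives the primary C12 alcohol.

Step 13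
Reactants: 19 methyl (4R,5R,8R,9S,10R)-12-hydroxy-13,14,15,16-tetranorclerod-1-en-18-oate
Product: 20 methyl (4R,5R,8R,9S,10R)-12-[(tert-butyldiphenylsilyl)oxy]-13,14,15,16-tetranorclerod-1-en-18-oate
Conditions: t-BuPh2SiCl, imidazole, DMF, rt
Reagents that add atoms: tert-butyl(chloro)diphenylsilane, CC(C)(C)[Si](Cl)(c1ccccc1)c1ccccc1
Why: Standard silylation of a primary alcohol; the tert-butyldiphenylsilyl ether withstands the amide base, the oxidant and the hydride reagents of steps 14–17.

Step 14
Reactants: 20 methyl (4R,5R,8R,9S,10R)-12-[(tert-butyldiphenylsilyl)oxy]-13,14,15,16-tetranorclerod-1-en-18-oate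
Product: 21 methyl (4R,5R,8R,9S,10R)-12-[(tert-butyldiphenylsilyl)oxy]-13,14,15,16-tetranorclerodan-18-oate
Conditions: H2 (1 atm), Pd/C (10 wt %), EtOAc, rt
Reagents that add atoms: none
Why: Heterogeneous hydrogenation of the cis-disubstituted C1=C2 alkene, the only alkene left after step 12; no stereocentre is created.

Step 15
Reactants: 21 methyl (4R,5R,8R,9S,10R)-12-[(tert-butyldiphenylsilyl)oxy]-13,14,15,16-tetranorclerodan-18-oate
Product: 24 methyl (5R,8R,9S,10R)-12-[(tert-butyldiphenylsilyl)oxy]-13,14,15,16-tetranorclerod-3-en-18-oate, via selenide 22 (not isolated), via selenoxide 23 (not isolated)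
Conditions: LiN(iPr)2, THF–HMPA, −78 → 0 °C; PhSeBr, −78 °C; then 30 % H2O2, pyridine, CH2Cl2, 0 °C → rt
Reagents that add atoms: none
Why: Ester-enolate selenenylation followed by selenoxide syn-elimination; C4 carries the only α-hydrogen and, C5 being quaternary, elimination from 23 can only run towards C3, giving the C3=C4 enoate regiospecifically.

Step 16
Reactants: 24 methyl (5R,8R,9S,10R)-12-[(tert-butyldiphenylsilyl)oxy]-13,14,15,16-tetranorclerod-3-en-18-oate
Product: 25 (5R,8R,9S,10R)-12-[(tert-butyldiphenylsilyl)oxy]-13,14,15,16-tetranorclerod-3-en-18-ol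
Conditions: iBu2AlH, CH2Cl2, −78 → 0 °C
Reagents that add atoms: none
Why: 1,2-Reduction of the conjugated ester by the aluminium hydride to the primary allylic alcohol; silyl ether and trisubstituted alkene are inert.

Step 17
Reactants: 25 (5R,8R,9S,10R)-12-[(tert-butyldiphenylsilyl)oxy]-13,14,15,16-tetranorclerod-3-en-18-ol
Product: 27 tert-butyl(diphenyl){[(5R,8R,9S,10R)-13,14,15,16-tetranorclerod-3-en-12-yl]oxy}silane, via sulfate monoester 26 (not isolated)
Conditions: SO3·pyridine, THF, 0 °C; then LiAlH4, 0 °C → rt
Reagents that add atoms: none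
Why: Deoxygenation of a primary allylic alcohol through its sulfate monoester; hydride displaces sulfate from 26 at the primary carbon (SN2), which keeps the alkene at C3=C4 and turns C18 into the methyl group, and the bulky silyl ether should survive LiAlH4 at this temperature.

Step 18
Reactants: 27 tert-butyl(diphenyl){[(5R,8R,9S,10R)-13,14,15,16-tetranorclerod-3-en-12-yl]oxy}silane
Product: 28 (5R,8R,9S,10R)-13,14,15,16-tetranorclerod-3-en-12-ol
Conditions: Bu4NF, THF, rt
Reagents that add atoms: none
Why: Fluoride-induced cleavage of the silyl ether; nothing else in 27 is sensitive to fluoride.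

Step 19
Reactants: 28 (5R,8R,9S,10R)-13,14,15,16-tetranorclerod-3-en-12-ol
Product: 29 (5R,8R,9S,10R)-12-iodo-13,14,15,16-tetranorclerod-3-ene
Conditions: I2, PPh3, imidazole, CH2Cl2, 0 °C → rt
Reagents that add atoms: iodine, II
Why: Appel-type iodination through the alkoxyphosphonium salt; SN2 displacement at the unhindered primary C12.

Step 20
Reactants: 30 but-2-yne-1,4-diol
Product: 31 4-[(tert-butyldimethylsilyl)oxy]but-2-yn-1-ol
Conditions: NaH (1 equiv), THF, 0 °C → rt; t-BuMe2SiCl
Reagents that add atoms: tert-butyl(chloro)dimethylsilane, CC(C)(C)[Si](C)(C)Cl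
Why: Monosilylation of the symmetrical diol through its sparingly soluble monosodium alkoxide, which suppresses bis-silylation.

Step 21
Reactants: 31 4-[(tert-butyldimethylsilyl)oxy]but-2-yn-1-ol
Product: 33 (2Z)-4-[(tert-butyldimethylsilyl)oxy]-3-iodobut-2-en-1-ol, via cyclic alkenylalanate 32 (not isolated)
Conditions: NaAlH2(OCH2CH2OMe)2, THF, 0 °C → rt; then I2, −78 → 0 °C
Reagents that add atoms: iodine, II
Why: Hydroxyl-directed trans-hydroalumination; hydride goes to the alkyne carbon nearer the alkoxide and aluminium to the carbon bearing the silyloxymethyl group (alanate 32), and iodinolysis with retention gives the (Z)-iodoalkene. This fixes the C13=C14 geometry and leaves the future O15 free while O16 is silylated.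

Step 22
Reactants: 33 (2Z)-4-[(tert-butyldimethylsilyl)oxy]-3-iodobut-2-en-1-ol; 34 icosanoic acid
Product: 35 (2Z)-4-[(tert-butyldimethylsilyl)oxy]-3-iodobut-2-en-1-yl icosanoate
Conditions: DCC, DMAP (cat.), CH2Cl2, rt
Reagents that add atoms: none
Why: Steglich esterification of the primary allylic alcohol with the fatty acid; the neutral conditions leave the alkenyl iodide and the silyl ether untouched.

Step 23
Reactants: 29 (5R,8R,9S,10R)-12-iodo-13,14,15,16-tetranorclerod-3-ene; 35 (2Z)-4-[(tert-butyldimethylsilyl)oxy]-3-iodobut-2-en-1-yl icosanoate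
Product: 37 (5R,8R,9S,10R,13E)-16-[(tert-butyldimethylsilyl)oxy]cleroda-3,13-dien-15-yl icosanoate, via alkylzinc iodide 36 (not isolated)
Conditions: Zn dust, LiCl, THF, 40 °C; then 35, PdCl2(dppf) (5 mol %), THF, rt
Reagents that add atoms: none
Why: Negishi sp3–sp2 coupling; zinc inserts into the primary C–I bond of 29, zerovalent palladium should add to the alkenyl iodide faster than it ionises the allylic ester, and transmetalation and reductive elimination form C12–C13 with retention of the alkene geometry; the alkylzinc tolerates the ester.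

Step 24
Reactants: 37 (5R,8R,9S,10R,13E)-16-[(tert-butyldimethylsilyl)oxy]cleroda-3,13-dien-15-yl icosanoate
Product: 38 (5R,8R,9S,10R,13E)-16-hydroxycleroda-3,13-dien-15-yl icosanoate
Conditions: HF·pyridine, pyridine, THF, 0 °C → rt
Reagents that add atoms: none
Why: Fluoride-mediated removal of the primary allylic silyl ether under buffered, non-basic conditions; the ester stays on O15 because the two CH2O groups are trans across the alkene.

## Compound list

1 | propanal | CCC=O | starting material
2 | but-3-en-2-one (methyl vinyl ketone) | CC(=O)C=C | starting material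
3 | (2R)-2-methyl-5-oxohexanal | CC(=O)CC[C@@H](C)C=O | intermediate
4 | (4R)-3-hydroxy-4-methylcyclohexan-1-one (C3 epimers) | O=C1CC[C@@H](C)C(O)C1 | intermediate (not isolated)
5 | (4R)-4-methylcyclohex-2-en-1-one | O=C1CC[C@@H](C)C=C1 | intermediate
6 | {[(3S,4R)-3,4-dimethylcyclohex-1-en-1-yl]oxy}trimethylsilane (methyls trans) | C[Si](C)(C)OC1=C[C@@H](C)[C@H](C)CC1 | intermediate
7 | (4R)-3,4-dimethylcyclohex-2-en-1-one | O=C1CC[C@@H](C)C(C)=C1 | intermediate
8 | {[(3S,4R)-3-ethenyl-3,4-dimethylcyclohex-1-en-1-yl]oxy}trimethylsilane (methyls cis) | C[Si](C)(C)OC1=C[C@@](C)(C=C)[C@H](C)CC1 | intermediate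
9 | (3S,4R)-3-ethenyl-3,4-dimethyl-2-[(trimethylsilyl)oxy]cyclohexan-1-one (C2 epimers) | O=C1CC[C@@H](C)[C@](C)(C=C)C1O[Si](C)(C)C | intermediate (not isolated)
10 | (3S,4R)-3-ethenyl-2-hydroxy-3,4-dimethylcyclohexan-1-one (C2 epimers) | O=C1CC[C@@H](C)[C@](C)(C=C)C1O | intermediate
11 | methyl (4R,5S)-5-formyl-4,5-dimethylhept-6-enoate | COC(=O)CC[C@@H](C)[C@](C)(C=C)C=O | intermediate
12 | methyl (4R,5S)-7-(diethoxyphosphoryl)-5-ethenyl-6-hydroxy-4,5-dimethylnon-8-enoate (present as lithium alkoxide, C6/C7 diastereomers) | COC(=O)CC[C@@H](C)[C@](C)(C=C)C(O)C(C=C)P(=O)(OCC)OCC | intermediate (not isolated)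
13 | methyl (4R,5S,6E)-5-ethenyl-4,5-dimethylnona-6,8-dienoate | COC(=O)CC[C@@H](C)[C@](C)(C=C)/C=C/C=C | intermediate
14 | (4R,5S,6E)-5-ethenyl-N-methoxy-N,4,5-trimethylnona-6,8-dienamide | CON(C)C(=O)CC[C@@H](C)[C@](C)(C=C)/C=C/C=C | intermediate (not isolated)
15 | (5R,6S,7E)-6-ethenyl-5,6-dimethyldeca-7,9-dien-2-one | CC(=O)CC[C@@H](C)[C@](C)(C=C)/C=C/C=C | intermediate
16 | methyl (2E,6R,7S,8E)-7-ethenyl-3,6,7-trimethylundeca-2,8,10-trienoate | COC(=O)/C=C(\C)CC[C@@H](C)[C@](C)(C=C)/C=C/C=C | intermediate
17 | methyl (4R,5R,8R,9S,10S)-13,14,15,16-tetranorcleroda-1,11-dien-18-oate (trans-fused; 4α-CO2Me, 5α-Me, 8α-Me, 9α-Me, 10β-H) | C=C[C@@]1(C)[C@H](C)CC[C@@]2(C)[C@H](C(=O)OC)CC=C[C@H]12 | intermediate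
18 | 9-[(4R,5R,8R,9S,10R)-18-methoxy-18-oxo-13,14,15,16-tetranorclerod-1-en-12-yl]-9-borabicyclo[3.3.1]nonane | B1(CC[C@@]2(C)[C@H](C)CC[C@@]3(C)[C@H](C(=O)OC)CC=C[C@H]23)C4CCCC1CCC4 | intermediate (not isolated)
19 | methyl (4R,5R,8R,9S,10R)-12-hydroxy-13,14,15,16-tetranorclerod-1-en-18-oate | OCC[C@@]1(C)[C@H](C)CC[C@@]2(C)[C@H](C(=O)OC)CC=C[C@H]12 | intermediate
20 | methyl (4R,5R,8R,9S,10R)-12-[(tert-butyldiphenylsilyl)oxy]-13,14,15,16-tetranorclerod-1-en-18-oate | CC(C)(C)[Si](OCC[C@@]1(C)[C@H](C)CC[C@@]2(C)[C@H](C(=O)OC)CC=C[C@H]12)(c1ccccc1)c1ccccc1 | intermediate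
21 | methyl (4R,5R,8R,9S,10R)-12-[(tert-butyldiphenylsilyl)oxy]-13,14,15,16-tetranorclerodan-18-oate | CC(C)(C)[Si](OCC[C@@]1(C)[C@H](C)CC[C@@]2(C)[C@H](C(=O)OC)CCC[C@H]12)(c1ccccc1)c1ccccc1 | intermediate
22 | methyl (5R,8R,9S,10R)-12-[(tert-butyldiphenylsilyl)oxy]-4-(phenylselanyl)-13,14,15,16-tetranorclerodan-18-oate (C4 not assigned) | CC(C)(C)[Si](OCC[C@@]1(C)[C@H](C)CC[C@@]2(C)C([Se]c3ccccc3)(C(=O)OC)CCC[C@H]12)(c1ccccc1)c1ccccc1 | intermediate (not isolated)
23 | methyl (5R,8R,9S,10R)-4-(benzeneseleninyl)-12-[(tert-butyldiphenylsilyl)oxy]-13,14,15,16-tetranorclerodan-18-oate (C4 not assigned) | CC(C)(C)[Si](OCC[C@@]1(C)[C@H](C)CC[C@@]2(C)C([Se](=O)c3ccccc3)(C(=O)OC)CCC[C@H]12)(c1ccccc1)c1ccccc1 | intermediate (not isolated)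
24 | methyl (5R,8R,9S,10R)-12-[(tert-butyldiphenylsilyl)oxy]-13,14,15,16-tetranorclerod-3-en-18-oate | CC(C)(C)[Si](OCC[C@@]1(C)[C@H](C)CC[C@@]2(C)C(C(=O)OC)=CCC[C@H]12)(c1ccccc1)c1ccccc1 | intermediate
25 | (5R,8R,9S,10R)-12-[(tert-butyldiphenylsilyl)oxy]-13,14,15,16-tetranorclerod-3-en-18-ol | CC(C)(C)[Si](OCC[C@@]1(C)[C@H](C)CC[C@@]2(C)C(CO)=CCC[C@H]12)(c1ccccc1)c1ccccc1 | intermediate
26 | pyridinium (5R,8R,9S,10R)-12-[(tert-butyldiphenylsilyl)oxy]-13,14,15,16-tetranorclerod-3-en-18-yl sulfate | CC(C)(C)[Si](OCC[C@@]1(C)[C@H](C)CC[C@@]2(C)C(COS(=O)(=O)[O-])=CCC[C@H]12)(c1ccccc1)c1ccccc1.c1cc[nH+]cc1 | intermediate (not isolated)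
27 | tert-butyl(diphenyl){[(5R,8R,9S,10R)-13,14,15,16-tetranorclerod-3-en-12-yl]oxy}silane | CC(C)(C)[Si](OCC[C@@]1(C)[C@H](C)CC[C@@]2(C)C(C)=CCC[C@H]12)(c1ccccc1)c1ccccc1 | intermediate
28 | (5R,8R,9S,10R)-13,14,15,16-tetranorclerod-3-en-12-ol | OCC[C@@]1(C)[C@H](C)CC[C@@]2(C)C(C)=CCC[C@H]12 | intermediate
29 | (5R,8R,9S,10R)-12-iodo-13,14,15,16-tetranorclerod-3-ene | ICC[C@@]1(C)[C@H](C)CC[C@@]2(C)C(C)=CCC[C@H]12 | intermediate
30 | but-2-yne-1,4-diol | OCC#CCO | starting material
31 | 4-[(tert-butyldimethylsilyl)oxy]but-2-yn-1-ol | CC(C)(C)[Si](C)(C)OCC#CCO | intermediate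
32 | sodium 3-{[(tert-butyldimethylsilyl)oxy]methyl}-2,2-bis(2-methoxyethoxy)-2,5-dihydro-1,2-oxaaluminol-2-uide (cyclic alkenylalanate) | [Na+].COCCO[Al-]1(OCCOC)OCC=C1CO[Si](C)(C)C(C)(C)C | intermediate (not isolated)
33 | (2Z)-4-[(tert-butyldimethylsilyl)oxy]-3-iodobut-2-en-1-ol | OC/C=C(\I)CO[Si](C)(C)C(C)(C)C | intermediate
34 | icosanoic acid | CCCCCCCCCCCCCCCCCCCC(=O)O | starting material
35 | (2Z)-4-[(tert-butyldimethylsilyl)oxy]-3-iodobut-2-en-1-yl icosanoate | CCCCCCCCCCCCCCCCCCCC(=O)OC/C=C(\I)CO[Si](C)(C)C(C)(C)C | intermediate
36 | [(5R,8R,9S,10R)-13,14,15,16-tetranorclerod-3-en-12-yl]zinc iodide | I[Zn]CC[C@@]1(C)[C@H](C)CC[C@@]2(C)C(C)=CCC[C@H]12 | intermediate (not isolated)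
37 | (5R,8R,9S,10R,13E)-16-[(tert-butyldimethylsilyl)oxy]cleroda-3,13-dien-15-yl icosanoate | CCCCCCCCCCCCCCCCCCCC(=O)OC/C=C(/CO[Si](C)(C)C(C)(C)C)CC[C@@]1(C)[C@H](C)CC[C@@]2(C)C(C)=CCC[C@H]12 | intermediate
38 | (5R,8R,9S,10R,13E)-16-hydroxycleroda-3,13-dien-15-yl icosanoate | CCCCCCCCCCCCCCCCCCCC(=O)OC/C=C(/CO)CC[C@@]1(C)[C@H](C)CC[C@@]2(C)C(C)=CCC[C@H]12 | target

## Step count and least certain steps

Total: 24 steps. Longest linear sequence: 21 steps (steps 1–19, then 23 and 24); the side-chain fragment takes 3 steps (20–22).

**Step 11 (key step).** The dienophile is a β,β-disubstituted enoate and the bond to C10 forms between two quaternary centres, so the cycloaddition may be slow. The endo transition state also places C19 under the diene and syn-diaxial to C20, so the endo preference may erode and cis-fused adducts may form. The alternative chair (C17 and vinyl axial) is not much higher in energy, so diene-face discrimination may be poor. The Lewis acid may also oligomerise the diene. The fallback changes the dienophile and sets out from 16: reduction with iBu2AlH gives (2E,6R,7S,8E)-7-ethenyl-3,6,7-trimethylundeca-2,8,10-trien-1-ol F1, and MnO2 oxidation gives the corresponding trienal F2. Aluminium-bound enals are much stronger dienophiles with a more pronounced endo preference, so cyclisation of F2 with Me2AlCl at low temperature should give (4R,5R,8R,9S,10S)-13,14,15,16-tetranorcleroda-1,11-dien-18-al F3. Oxidation with NaClO2 (2-methylbut-2-ene as scavenger) gives the acid F4, and methylation with trimethylsilyldiazomethane returns to the route at 17.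

**Step 8.** The ambident phosphonate anion may attack the hindered α-quaternary aldehyde through its γ-carbon, and the elimination may not be fully E-selective. The fallback sets out from 11: iodo-olefination with CHI3 and CrCl2 (divalent chromium; Takai reaction) should give methyl (4R,5S,6E)-5-ethenyl-7-iodo-4,5-dimethylhept-6-enoate F5 with high E-selectivity for a bulky aldehyde. Stille coupling of F5 with tributyl(vinyl)stannane under Pd(PPh3)4 returns to the route at 13.

**Step 10.** Olefination of a methyl ketone may give insufficient E/Z discrimination, and the isomers may be hard to separate. The fallback builds the trisubstituted alkene by syn-carbometalation and sets out from 13: partial reduction with iBu2AlH at −78 °C gives (4R,5S,6E)-5-ethenyl-4,5-dimethylnona-6,8-dienal F6, and Ohira–Bestmann homologation gives (3E,5S,6R)-5-ethenyl-5,6-dimethyldeca-1,3-dien-9-yne F7. Cp2ZrCl2-catalysed methylalumination of F7 with Me3Al, followed by trapping of the alkenylalane with methyl chloroformate, places methyl and ester cis by mechanism and returns to the route at 16.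

**Step 15.** Deprotonation or C-selenenylation at C4 may be incomplete because this carbon is flanked by the quaternary C5. The fallback moves the dehydrogenation to the more acidic aldehyde and sets out from 21: LiAlH4 gives (4R,5R,8R,9S,10R)-12-[(tert-butyldiphenylsilyl)oxy]-13,14,15,16-tetranorclerodan-18-ol F8, and Dess–Martin periodinane gives the 18-al F9. Dehydrogenation with IBX gives (5R,8R,9S,10R)-12-[(tert-butyldiphenylsilyl)oxy]-13,14,15,16-tetranorclerod-3-en-18-al F10, and 1,2-reduction with NaBH4 and CeCl3 returns to the route at 25.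

**Step 23.** Zerovalent palladium may ionise the allylic icosanoate (π-allyl formation with loss or transposition of the ester) in competition with oxidative addition to the C–I bond; zinc insertion may be sluggish, and β-hydride elimination may occur. The fallback couples before acylation and sets out from 33 and 36: silylation of 33 with Et3SiCl gives tert-butyl{[(2Z)-2-iodo-4-[(triethylsilyl)oxy]but-2-en-1-yl]oxy}dimethylsilane F11, which has no ionisable allylic ester. Negishi coupling of F11 with 36 gives (5R,8R,9S,10R,13E)-16-[(tert-butyldimethylsilyl)oxy]-15-[(triethylsilyl)oxy]cleroda-3,13-diene F12. Selective methanolysis of the more labile triethylsilyl ether (pyridinium p-toluenesulfonate, MeOH, 0 °C) gives (5R,8R,9S,10R,13E)-16-[(tert-butyldimethylsilyl)oxy]cleroda-3,13-dien-15-ol F13, and Steglich esterification with 34 returns to the route at 37.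

## Further compounds

F1 | step 11 | (2E,6R,7S,8E)-7-ethenyl-3,6,7-trimethylundeca-2,8,10-trien-1-ol | OC/C=C(\C)CC[C@@H](C)[C@](C)(C=C)/C=C/C=C
F2 | step 11 | (2E,6R,7S,8E)-7-ethenyl-3,6,7-trimethylundeca-2,8,10-trienal | O=C/C=C(\C)CC[C@@H](C)[C@](C)(C=C)/C=C/C=C
F3 | step 11 | (4R,5R,8R,9S,10S)-13,14,15,16-tetranorcleroda-1,11-dien-18-al | C=C[C@@]1(C)[C@H](C)CC[C@@]2(C)[C@H](C=O)CC=C[C@H]12
F4 | step 11 | (4R,5R,8R,9S,10S)-13,14,15,16-tetranorcleroda-1,11-dien-18-oic acid | C=C[C@@]1(C)[C@H](C)CC[C@@]2(C)[C@H](C(=O)O)CC=C[C@H]12
F5 | step 8 | methyl (4R,5S,6E)-5-ethenyl-7-iodo-4,5-dimethylhept-6-enoate | COC(=O)CC[C@@H](C)[C@](C)(C=C)/C=C/I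
F6 | step 10 | (4R,5S,6E)-5-ethenyl-4,5-dimethylnona-6,8-dienal | O=CCC[C@@H](C)[C@](C)(C=C)/C=C/C=C
F7 | step 10 | (3E,5S,6R)-5-ethenyl-5,6-dimethyldeca-1,3-dien-9-yne | C#CCC[C@@H](C)[C@](C)(C=C)/C=C/C=C
F8 | step 15 | (4R,5R,8R,9S,10R)-12-[(tert-butyldiphenylsilyl)oxy]-13,14,15,16-tetranorclerodan-18-ol | CC(C)(C)[Si](OCC[C@@]1(C)[C@H](C)CC[C@@]2(C)[C@H](CO)CCC[C@H]12)(c1ccccc1)c1ccccc1
F9 | step 15 | (4R,5R,8R,9S,10R)-12-[(tert-butyldiphenylsilyl)oxy]-13,14,15,16-tetranorclerodan-18-al | CC(C)(C)[Si](OCC[C@@]1(C)[C@H](C)CC[C@@]2(C)[C@H](C=O)CCC[C@H]12)(c1ccccc1)c1ccccc1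
F10 | step 15 | (5R,8R,9S,10R)-12-[(tert-butyldiphenylsilyl)oxy]-13,14,15,16-tetranorclerod-3-en-18-al | CC(C)(C)[Si](OCC[C@@]1(C)[C@H](C)CC[C@@]2(C)C(C=O)=CCC[C@H]12)(c1ccccc1)c1ccccc1
F11 | step 23 | tert-butyl{[(2Z)-2-iodo-4-[(triethylsilyl)oxy]but-2-en-1-yl]oxy}dimethylsilane | CC[Si](CC)(CC)OC/C=C(\I)CO[Si](C)(C)C(C)(C)C
F12 | step 23 | (5R,8R,9S,10R,13E)-16-[(tert-butyldimethylsilyl)oxy]-15-[(triethylsilyl)oxy]cleroda-3,13-diene | CC[Si](CC)(CC)OC/C=C(/CO[Si](C)(C)C(C)(C)C)CC[C@@]1(C)[C@H](C)CC[C@@]2(C)C(C)=CCC[C@H]12
F13 | step 23 | (5R,8R,9S,10R,13E)-16-[(tert-butyldimethylsilyl)oxy]cleroda-3,13-dien-15-ol | OC/C=C(/CO[Si](C)(C)C(C)(C)C)CC[C@@]1(C)[C@H](C)CC[C@@]2(C)C(C)=CCC[C@H]12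
A1 | alternative 1 | (1E)-1-[(tert-butyldimethylsilyl)oxy]buta-1,3-diene | C=C/C=C/O[Si](C)(C)C(C)(C)C
A2 | alternative 1 | (2E)-4-(benzyloxy)-2-methylbut-2-enal | O=C/C(C)=C/COCc1ccccc1
A3 | alternative 1 | 6-[(benzyloxy)methyl]-2-[(tert-butyldimethylsilyl)oxy]-1-methylcyclohex-3-ene-1-carbaldehyde | O=C[C@@]1(C)[C@@H](O[Si](C)(C)C(C)(C)C)C=CC[C@@H]1COCc1ccccc1
A4 | alternative 2 | 13,14,15,16-tetranor-ent-labd-8(17)-en-12-yl pivalate | CC(C)(C)C(=O)OCC[C@@H]1C(=C)CC[C@@H]2C(C)(C)CCC[C@@]12C
A5 | alternative 2 | 13,14,15,16-tetranorclerod-3-en-12-yl pivalate | CC(C)(C)C(=O)OCC[C@@]1(C)[C@H](C)CC[C@@]2(C)C(C)=CCC[C@H]12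
A6 | alternative 3 | 1-diazo-4-(2-ethenyl-2,3-dimethyl-6-methylidenecyclohexyl)butan-2-one (C8, C9, C10 as in the target) | C=C[C@@]1(C)[C@H](C)CCC(=C)[C@@H]1CCC(=O)C=[N+]=[N-]
A7 | alternative 3 | 3-oxo-4,19-cyclo-13,14,15,16,18-pentanorclerod-11-ene | C=C[C@@]1(C)[C@H](C)CC[C@@]23C[C@@H]2C(=O)CC[C@H]13
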